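## Retrosynthetic overview
1. The target comes from its 3-carbaldehyde triacetate by one global hydride reduction (CHO to CH2OH, three OAc to OH).
2. That aldehyde comes from a 3-arylpropanal and sinapyl alcohol diacetate in one catalytic asymmetric oxidative [4+2]. The C8–C8' bond joins the aldehyde α-carbon, made electrophilic as its enamine radical cation (a one-electron enolonium equivalent), to the nucleophilic β-carbon of the styrene.
3. The C7' benzylic cation formed in the same flask is captured by ring A (C7'–C6 bond). Ring B is the only ring built and closes in this step. Rings A and C are bought.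
4. The 3-arylpropanal comes from vanillin acetate (two-carbon Wittig homologation, C=C hydrogenation). The styrene comes from 4-allyl-2,6-dimethoxyphenol (acetylation, allylic C–H acetoxylation).
5. The acetates shield the phenols and both arenes from the oxidant and are cleaved in the final hydride step, so there is no separate deprotection.

Numbering: lignan C7–C9 is the side chain of the ring A unit and C7'–C9' is the side chain of the syringyl unit. Tetralin C1 = C7' (aryl-bearing), C2 = C8', C3 = C8, C4 = C7.

Assumption: the sense of induction follows the usual shielding model of the imidazolidinone, in which the benzyl group covers one enamine face. If the antipode formed, the equally available (2S,5S)-catalyst would be used.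

## Route

Step 1
Reactants: 1 4-formyl-2-methoxyphenyl acetate (vanillin acetate); 2 (triphenylphosphoranylidene)acetaldehyde
Product: 3 (E)-3-(4-acetoxy-3-methoxyphenyl)prop-2-enal
Conditions: 2 (1.1 equiv), toluene, 80 °C
Reagents that add atoms: none
Why: Wittig olefination with a stabilised, non-basic formyl ylide gives the (E)-enal and leaves the aryl acetate untouched; no stereocentre is formed.

Step 2
Reactants: 3 (E)-3-(4-acetoxy-3-methoxyphenyl)prop-2-enal
Product: 4 3-(4-acetoxy-3-methoxyphenyl)propanal
Conditions: H2 (1 atm), 10% Pd/C, EtOAc, rt, stopped at 1 equiv H2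
Reagents that add atoms: none
Why: Heterogeneous catalytic hydrogenation saturates the conjugated C=C much faster than it reduces the aldehyde, and the aryl acetate and methyl ether are inert.

Step 3
Reactants: 5 4-allyl-2,6-dimethoxyphenol
Product: 6 4-allyl-2,6-dimethoxyphenyl acetate
Conditions: Ac2O, pyridine, rt
Reagents that add atoms: acetic anhydride, CC(=O)OC(C)=O
Why: Plain O-acylation of the phenol, which removes the oxidisable OH and raises the oxidation potential of ring C so that it survives steps 4 and 5.

Step 4
Reactants: 6 4-allyl-2,6-dimethoxyphenyl acetate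
Product: 7 (E)-3-(4-acetoxy-3,5-dimethoxyphenyl)prop-2-enyl acetate (sinapyl alcohol diacetate)
Conditions: Pd(OAc)2 (10 mol%), 1,4-benzoquinone (2 equiv), DMSO/AcOH 1:1, 4 Å MS, 40 °C
Reagents that add atoms: acetic acid, CC(=O)O
Why: Sulfoxide-promoted Pd-catalysed allylic C–H acetoxylation, in which divalent palladium cleaves the benzylic-allylic C–H bond to a 1-aryl-π-allyl complex, acetate attacks the unhindered terminus so that styrene conjugation is kept (linear E product), and benzoquinone reoxidises zerovalent palladium.

Step 5
Reactants: 4 3-(4-acetoxy-3-methoxyphenyl)propanal; 7 (E)-3-(4-acetoxy-3,5-dimethoxyphenyl)prop-2-enyl acetate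
Product: 10 (1R,2S,3S)-7-acetoxy-1-(4-acetoxy-3,5-dimethoxyphenyl)-2-(acetoxymethyl)-6-methoxy-1,2,3,4-tetrahydronaphthalene-3-carbaldehyde, via E-enamine 8 (not isolated), via benzylic cation 9 (not isolated)
Conditions: (2R,5R)-5-benzyl-2-tert-butyl-3-methylimidazolidin-4-one·TFA (20 mol%), pre-formed [Fe(phen)3](SbF6)3 (phen = 1,10-phenanthroline, 2.5 equiv), Na2HPO4 (3 equiv), 7 (2 equiv, excess recovered), DME/MeCN, −30 °C
Reagents that add atoms: none
Why: Proposed new method: the closest known reaction type is the organo-SOMO radical-polar crossover formal [4+2] of 3-arylpropanals with simple styrenes, extended here to a β-substituted cinnamyl acetate; the trivalent iron oxidant takes one electron from enamine 8 to give a 3π radical cation whose α-carbon C8 is electrophilic, this carbon bonds through the face not covered by the catalyst benzyl group (C3 = S) to the nucleophilic styrene carbon C8' in a staggered open transition state with the styryl unit anti to the iminium carbon and CH2OAc in the slot next to H (C2 = S, trans to C3), a second oxidation gives benzylic cation 9, and ring A closes para to its OMe by Friedel-Crafts alkylation through a chair-like array with all three substituents pseudo-equatorial (C1 = R, trans to C2).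

Step 6
Reactants: 10 (1R,2S,3S)-7-acetoxy-1-(4-acetoxy-3,5-dimethoxyphenyl)-2-(acetoxymethyl)-6-methoxy-1,2,3,4-tetrahydronaphthalene-3-carbaldehyde
Product: 11 (6S,7S,8R)-8-(4-hydroxy-3,5-dimethoxyphenyl)-6,7-bis(hydroxymethyl)-3-methoxy-5,6,7,8-tetrahydronaphthalen-2-ol (target; 1R,2S,3S in tetralin numbering)
Conditions: LiAlH4 (6 equiv), THF, 0 °C to rt; aq. potassium sodium tartrate work-up under argon
Reagents that add atoms: none
Why: LiAlH4 hydride reduction turns the aldehyde into the C3 hydroxymethyl group and reductively cleaves all three acetates in one operation, and the aldehyde is reduced faster than it can enolise, so none of the three stereocentres is disturbed.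

## Compound list
1 | 4-formyl-2-methoxyphenyl acetate (vanillin acetate) | CC(=O)Oc1ccc(C=O)cc1OC | starting material
2 | (triphenylphosphoranylidene)acetaldehyde | O=CC=P(c1ccccc1)(c1ccccc1)c1ccccc1 | starting material
3 | (E)-3-(4-acetoxy-3-methoxyphenyl)prop-2-enal | CC(=O)Oc1ccc(/C=C/C=O)cc1OC | intermediate
4 | 3-(4-acetoxy-3-methoxyphenyl)propanal | CC(=O)Oc1ccc(CCC=O)cc1OC | intermediate
5 | 4-allyl-2,6-dimethoxyphenol | C=CCc1cc(OC)c(O)c(OC)c1 | starting material
6 | 4-allyl-2,6-dimethoxyphenyl acetate | C=CCc1cc(OC)c(OC(C)=O)c(OC)c1 | intermediate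
7 | (E)-3-(4-acetoxy-3,5-dimethoxyphenyl)prop-2-enyl acetate | CC(=O)OC/C=C/c1cc(OC)c(OC(C)=O)c(OC)c1 | intermediate
8 | E-enamine: N1-[(E)-3-(4-acetoxy-3-methoxyphenyl)prop-1-enyl] derivative of the (2R,5R)-imidazolidinone catalyst | CN1C(=O)[C@@H](Cc2ccccc2)N(/C=C/Cc2ccc(OC(C)=O)c(OC)c2)[C@H]1C(C)(C)C | intermediate
9 | benzylic cation: catalyst iminium of the open-chain C8–C8' adduct (C8 and C8' set) carrying the C7' carbocation | CN1C(=O)[C@@H](Cc2ccccc2)[N+](=C[C@@H](Cc2ccc(OC(C)=O)c(OC)c2)[C@@H](COC(C)=O)[CH+]c2cc(OC)c(OC(C)=O)c(OC)c2)[C@H]1C(C)(C)C | intermediate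
10 | (1R,2S,3S)-7-acetoxy-1-(4-acetoxy-3,5-dimethoxyphenyl)-2-(acetoxymethyl)-6-methoxy-1,2,3,4-tetrahydronaphthalene-3-carbaldehyde | COc1cc2c(cc1OC(C)=O)[C@@H](c1cc(OC)c(OC(C)=O)c(OC)c1)[C@H](COC(C)=O)[C@@H](C=O)C2 | intermediate
11 | (6S,7S,8R)-8-(4-hydroxy-3,5-dimethoxyphenyl)-6,7-bis(hydroxymethyl)-3-methoxy-5,6,7,8-tetrahydronaphthalen-2-ol | COc1cc2c(cc1O)[C@@H](c1cc(OC)c(O)c(OC)c1)[C@H](CO)[C@@H](CO)C2 | target

## Step count and risks
Total steps: 6. Longest linear sequence: 4 (1 → 3 → 4 → 10 → 11, or 5 → 6 → 7 → 10 → 11).

**Step 5 (highest risk).**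
- The β-substituted, only moderately nucleophilic styrene 7 may add too slowly, so that enamine homocoupling competes.
- Facial control at C8' may be modest. The minor C2 epimer must be removed by chromatography, not by epimerising C3, because epimerisation would erode the ee.
- The C9' acetate or water may intercept cation 9 before ring A does.

Fallback: split the cascade into two operations. From 4 and 7, the same imidazolidinone with (NH4)2Ce(NO3)6 and NaHCO3 in wet DME at −40 °C runs the known styrene carbo-oxidation mode, in which nitrate captures the benzylic cation. This gives (2S,3S)-2-(4-acetoxy-3-methoxybenzyl)-3-(acetoxymethyl)-4-(4-acetoxy-3,5-dimethoxyphenyl)-4-(nitrooxy)butanal F1, and both C4 epimers are usable. A separate ionisation (BF3·OEt2, 2,6-di-tert-butylpyridine, CH2Cl2, −40 °C) then closes ring B by Friedel-Crafts alkylation under chair control. This comes back to the route at 10.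

**Step 4.** Allylarenes can isomerise to the propenylarene under divalent palladium, or give branched acetate or Wacker ketone.

Fallback: make the isomerisation the plan and install the acetate by metathesis instead of C–H oxidation. From 6, RuHCl(CO)(PPh3)3 (1 mol%) in toluene at 80 °C gives (E)-2,6-dimethoxy-4-(prop-1-enyl)phenyl acetate F2. Cross-metathesis with (Z)-but-2-ene-1,4-diyl diacetate (3 equiv, second-generation Hoveyda-Grubbs catalyst, CH2Cl2, 40 °C) exchanges the ethylidene terminus for CHCH2OAc. This comes back to the route at 7.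

**Step 1.** The formyl ylide reacts slowly with this fairly electron-rich aldehyde, and the product enal can be homologated a second time to the dienal.

Fallback: build the saturated C3 chain without any enal. From 1, a three-component reductive Knoevenagel alkylation (Meldrum's acid, Hantzsch ester, L-proline 20 mol%, EtOH, rt) gives 5-(4-acetoxy-3-methoxybenzyl)-2,2-dimethyl-1,3-dioxane-4,6-dione F3. Lewis-base-promoted hydrosilylation (PhSiH3, Et3N, THF, rt, then water) reduces one carbonyl and fragments the ring to the aldehyde. This bypasses 3 and comes back to the route at 4.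

## Further compounds
F1 | step 5 | (2S,3S)-2-(4-acetoxy-3-methoxybenzyl)-3-(acetoxymethyl)-4-(4-acetoxy-3,5-dimethoxyphenyl)-4-(nitrooxy)butanal (C4 epimers) | O=C[C@@H](Cc1ccc(OC(C)=O)c(OC)c1)[C@@H](COC(C)=O)C(O[N+](=O)[O-])c1cc(OC)c(OC(C)=O)c(OC)c1
F2 | step 4 | (E)-2,6-dimethoxy-4-(prop-1-enyl)phenyl acetate | C/C=C/c1cc(OC)c(OC(C)=O)c(OC)c1
F3 | step 1 | 5-(4-acetoxy-3-methoxybenzyl)-2,2-dimethyl-1,3-dioxane-4,6-dione | CC(=O)Oc1ccc(CC2C(=O)OC(C)(C)OC2=O)cc1OC
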